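Ring locants are those of the target name: C1 = CCl(CH2Br), C2 = CHCl, C3 = CH2, C4 = CHCl, C5 = C(CH3)(chloroethenyl), C6 = CH2. Everything rests on a [4+2] disconnection of the cyclohexane into C3–C4–C5–C6 (a 2-silyloxy-3-methyl-1,3-diene) and C1–C2 (a (Z)-2,3-dichloro enal). The feature exploited is the cis-vicinal dichloride at C1/C2, the imprint of a (Z)-dichloroalkene: one catalytic enantioselective Diels–Alder reaction forms C1–C6 and C2–C3, sets both chlorinated stereocentres and leaves a regiodefined silyl enol ether (C4=C5), from which the quaternary C5 and the C4 chloride are installed by catalyst control and relay.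

Key step: step 4

Assumption: the (R)-oxazaborolidinium catalyst (step 4) and the (S,S)-bipyridine ligand (step 6) are taken to give the facial senses drawn; if either published model predicts the opposite face for these substrates, the enantiomeric catalyst or ligand is used without other change.

Step 1
Reactants: 1 mucochloric acid (3,4-dichloro-5-hydroxyfuran-2(5H)-one)
Product: 2 (2Z)-2,3-dichloroprop-2-enoic acid
Conditions: NaOH (aq), 0 °C to rt; then HCl (aq)
Reagents that add atoms: none
Why: hydroxide adds to the formyl group of the open-chain tautomer and the adduct expels the chlorine-stabilised vinyl anion (haloform-type retro-Claisen C–C cleavage), which is protonated with retention, so the cis arrangement of the two chlorines should be kept.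

Step 2
Reactants: 2 (2Z)-2,3-dichloroprop-2-enoic acid
Product: 4 (2Z)-2,3-dichloroprop-2-enal, via acid chloride 3 (not isolated)
Conditions: (COCl)2, DMF (cat.), CH2Cl2, 0 °C to rt; then LiAlH(Ot-Bu)3, THF, −78 °C
Reagents that add atoms: none
Why: acid chloride formation followed by partial reduction with the hindered hydride LiAlH(Ot-Bu)3 should stop at the aldehyde, because the tetrahedral adduct persists at −78 °C, and should leave the alkene geometry untouched.

Step 3
Reactants: 5 3-methylbut-3-en-2-one
Product: 6 tert-butyl(dimethyl)[(3-methylbuta-1,3-dien-2-yl)oxy]silane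
Conditions: TBSOTf, Et3N, Et2O, 0 °C
Reagents that add atoms: tert-butyldimethylsilyl trifluoromethanesulfonate, CC(C)(C)[Si](C)(C)OS(=O)(=O)C(F)(F)F
Why: soft enolisation and O-silylation at the only enolisable position (the acetyl methyl group) should give the 2-silyloxy diene (silyl enol ether formation).

Step 4
Reactants: 4 (2Z)-2,3-dichloroprop-2-enal; 6 tert-butyl(dimethyl)[(3-methylbuta-1,3-dien-2-yl)oxy]silane
Product: 8 [(1S,6S)-4-{[tert-butyl(dimethyl)silyl]oxy}-1,6-dichloro-3-methylcyclohex-3-en-1-yl]methanol, via cycloadduct aldehyde 7 (not isolated)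
Conditions: (R)-3,3-diphenyl-1-(2-methylphenyl)tetrahydro-1H,3H-pyrrolo[1,2-c][1,3,2]oxazaborole (20 mol %), HNTf2 (18 mol %), CH2Cl2, −78 °C; then NaBH4, MeOH, −78 to −40 °C; AcOH quench
Reagents that add atoms: none
Why: The N-protonated oxazaborolidine binds the formyl oxygen of 4 (the formyl C–H held by the ring oxygen), and the s-trans enal then undergoes a concerted, asynchronous, normal-electron-demand [4+2] cycloaddition with the s-cis diene 6; the closest known reaction type is the oxazaborolidinium-catalysed enantioselective Diels–Alder reaction of 2-haloacroleins with 2-silyloxy-1,3-dienes. The cyclohexene ring is closed by an intermolecular [4π+2π] addition, suprafacial on both partners, in which C1–C6 and C2–C3 form in the same event. C1 and C2 become stereocentres: their relative cis-dichloro configuration is dictated by the Z geometry of 4, which a concerted addition transfers unchanged, and their absolute configuration by the catalyst, which shields one face of the bound enal; endo/exo orientation is without consequence because both diene termini are CH2. The step needs "para" regioselectivity, secured by the silyloxy group, which makes the adjacent CH2 terminus (future C3) the nucleophilic end that bonds to the β-carbon of the enal (C2) and outweighs the methyl group. It also needs cycloaddition to outrun Mukaiyama-type addition to the formyl group and loss of chloride, which the α-substitution of the enal, the concerted pathway and −78 °C should secure. The labile α-chloro aldehyde 7 is reduced in the same flask by NaBH4 (1,2-reduction), kept cold so that the chlorohydrin does not close to an epoxide.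

Step 5
Reactants: 8 [(1S,6S)-4-{[tert-butyl(dimethyl)silyl]oxy}-1,6-dichloro-3-methylcyclohex-3-en-1-yl]methanol
Product: 10 {[(4R,5S)-4-(bromomethyl)-4,5-dichloro-2-methylcyclohex-1-en-1-yl]oxy}(tert-butyl)dimethylsilane, via primary triflate 9 (not isolated)
Conditions: Tf2O, 2,6-lutidine, CH2Cl2, −78 °C; then Bu4NBr, −78 °C to rt
Reagents that add atoms: tetrabutylammonium bromide, CCCC[N+](CCCC)(CCCC)CCCC.[Br-]
Why: the neopentyl-type primary alcohol is converted into its triflate, which should undergo SN2 displacement by bromide below room temperature under base-buffered conditions that the silyl enol ether tolerates; no stereocentre is touched.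

Step 6
Reactants: 10 {[(4R,5S)-4-(bromomethyl)-4,5-dichloro-2-methylcyclohex-1-en-1-yl]oxy}(tert-butyl)dimethylsilane
Product: 11 (2R,4R,5S)-4-(bromomethyl)-4,5-dichloro-2-(hydroxymethyl)-2-methylcyclohexan-1-one
Conditions: aq. HCHO, Sc(OTf)3 (10 mol %), (S,S)-6,6'-bis(1-hydroxy-2,2-dimethylpropyl)-2,2'-bipyridine (12 mol %), DME/H2O (9:1), −20 °C
Reagents that add atoms: formaldehyde, C=O
Why: catalytic asymmetric Mukaiyama aldol hydroxymethylation of the regiodefined tetrasubstituted silyl enol ether under Lewis-acidic conditions (no enolate equilibration toward C3, hence no β-elimination of the C2 chloride); the ring itself offers little facial bias because either substituent at C1 can sit pseudoaxial, so the chiral scandium–bipyridine complex should decide the face and place CH2OH cis to the C1 chlorine, creating the quaternary centre C5.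

Step 7
Reactants: 11 (2R,4R,5S)-4-(bromomethyl)-4,5-dichloro-2-(hydroxymethyl)-2-methylcyclohexan-1-one
Product: 12 (1R,4S,5R)-5-(bromomethyl)-4,5-dichloro-1-methyl-2-oxocyclohexane-1-carbaldehyde
Conditions: Dess–Martin periodinane, CH2Cl2, 0 °C to rt
Reagents that add atoms: none
Why: Dess–Martin oxidation of the primary alcohol under neutral conditions should give the non-enolisable β-keto aldehyde without retro-aldol loss of formaldehyde or elimination of the β-chlorine.

Step 8
Reactants: 12 (1R,4S,5R)-5-(bromomethyl)-4,5-dichloro-1-methyl-2-oxocyclohexane-1-carbaldehyde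
Product: 13 (2R,4R,5S)-4-(bromomethyl)-4,5-dichloro-2-[(E)-2-chloroethenyl]-2-methylcyclohexan-1-one
Conditions: CrCl2, CHCl3, THF, 65 °C
Reagents that add atoms: chloroform, ClC(Cl)Cl
Why: Takai–Utimoto chloro-olefination, in which the geminal dichromium species from CHCl3 adds to the aldehyde only (the ketone is inert) and elimination from the β-oxido chromium adduct should give the (E)-chloroalkene, the bulky quaternary substituent reinforcing E selectivity.

Step 9
Reactants: 13 (2R,4R,5S)-4-(bromomethyl)-4,5-dichloro-2-[(E)-2-chloroethenyl]-2-methylcyclohexan-1-one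
Product: 14 (1S,2R,4R,5S)-4-(bromomethyl)-4,5-dichloro-2-[(E)-2-chloroethenyl]-2-methylcyclohexan-1-ol
Conditions: LiBH(s-Bu)3, THF, −78 °C; then aq. NH4Cl, −78 °C
Reagents that add atoms: none
Why: diastereoselective ketone reduction in which the bulky trialkylborohydride should attack from the equatorial direction (as in the reduction of 4,4-dimethyl-3-keto triterpenoids to axial alcohols), giving the axial C4 alcohol trans to the chloroethenyl group, with carbonyl addition at −78 °C outrunning enolisation toward the β-chloride.

Step 10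
Reactants: 14 (1S,2R,4R,5S)-4-(bromomethyl)-4,5-dichloro-2-[(E)-2-chloroethenyl]-2-methylcyclohexan-1-ol
Product: 15 violacene, (1R,2S,4R,5R)-1-(bromomethyl)-1,2,4-trichloro-5-[(E)-2-chloroethenyl]-5-methylcyclohexane
Conditions: PPh3, N-chlorosuccinimide, THF, 0 °C to rt
Reagents that add atoms: N-chlorosuccinimide, O=C1CCC(=O)N1Cl
Why: Appel-type chlorination in which the axial alkoxyphosphonium ion should be displaced by chloride with inversion (SN2), placing the C4 chlorine equatorial and cis to the chloroethenyl group as in the target; this is a neopentyl-type displacement of the kind used for cyclohexanols flanked by a methyl/vinyl quaternary carbon.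

Compound list
1 | mucochloric acid (3,4-dichloro-5-hydroxyfuran-2(5H)-one) | O=C1OC(O)C(Cl)=C1Cl | starting material
2 | (2Z)-2,3-dichloroprop-2-enoic acid | OC(=O)/C(Cl)=C/Cl | intermediate
3 | (2Z)-2,3-dichloroprop-2-enoyl chloride | ClC(=O)/C(Cl)=C/Cl | intermediate
4 | (2Z)-2,3-dichloroprop-2-enal | O=C/C(Cl)=C/Cl | intermediate
5 | 3-methylbut-3-en-2-one | CC(=O)C(C)=C | starting material
6 | tert-butyl(dimethyl)[(3-methylbuta-1,3-dien-2-yl)oxy]silane | C=C(O[Si](C)(C)C(C)(C)C)C(C)=C | intermediate
7 | (1S,6S)-4-{[tert-butyl(dimethyl)silyl]oxy}-1,6-dichloro-3-methylcyclohex-3-ene-1-carbaldehyde | CC=1C[C@](Cl)(C=O)[C@@H](Cl)CC=1O[Si](C)(C)C(C)(C)C | intermediate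
8 | [(1S,6S)-4-{[tert-butyl(dimethyl)silyl]oxy}-1,6-dichloro-3-methylcyclohex-3-en-1-yl]methanol | CC=1C[C@](Cl)(CO)[C@@H](Cl)CC=1O[Si](C)(C)C(C)(C)C | intermediate
9 | [(1S,6S)-4-{[tert-butyl(dimethyl)silyl]oxy}-1,6-dichloro-3-methylcyclohex-3-en-1-yl]methyl trifluoromethanesulfonate | CC=1C[C@](Cl)(COS(=O)(=O)C(F)(F)F)[C@@H](Cl)CC=1O[Si](C)(C)C(C)(C)C | intermediate
10 | {[(4R,5S)-4-(bromomethyl)-4,5-dichloro-2-methylcyclohex-1-en-1-yl]oxy}(tert-butyl)dimethylsilane | CC=1C[C@](Cl)(CBr)[C@@H](Cl)CC=1O[Si](C)(C)C(C)(C)C | intermediate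
11 | (2R,4R,5S)-4-(bromomethyl)-4,5-dichloro-2-(hydroxymethyl)-2-methylcyclohexan-1-one | C[C@]1(CO)C[C@](Cl)(CBr)[C@@H](Cl)CC1=O | intermediate
12 | (1R,4S,5R)-5-(bromomethyl)-4,5-dichloro-1-methyl-2-oxocyclohexane-1-carbaldehyde | C[C@]1(C=O)C[C@](Cl)(CBr)[C@@H](Cl)CC1=O | intermediate
13 | (2R,4R,5S)-4-(bromomethyl)-4,5-dichloro-2-[(E)-2-chloroethenyl]-2-methylcyclohexan-1-one | C[C@]1(/C=C/Cl)C[C@](Cl)(CBr)[C@@H](Cl)CC1=O | intermediate
14 | (1S,2R,4R,5S)-4-(bromomethyl)-4,5-dichloro-2-[(E)-2-chloroethenyl]-2-methylcyclohexan-1-ol | C[C@]1(/C=C/Cl)C[C@](Cl)(CBr)[C@@H](Cl)C[C@@H]1O | intermediate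
15 | violacene, (1R,2S,4R,5R)-1-(bromomethyl)-1,2,4-trichloro-5-[(E)-2-chloroethenyl]-5-methylcyclohexane | C[C@]1(/C=C/Cl)C[C@](Cl)(CBr)[C@@H](Cl)C[C@H]1Cl | target

Total step count: 10. Longest linear sequence: 9 (steps 1, 2 and 4 to 10; step 3 is a one-step branch).

Steps most likely to fail

Step 10. The chloride has to enter at a secondary carbon next to the quaternary C5. What may go wrong is E2 loss of the activated axial oxygen (anti-periplanar hydrogen at C3) or a cationic 1,2-shift instead of substitution. The fallback replaces inversion by retention and sets out from ketone 13. NaBH4 with CeCl3·7H2O (MeOH, −78 °C) should deliver hydride axially and give the equatorial alcohol (1R,2R,4R,5S)-4-(bromomethyl)-4,5-dichloro-2-[(E)-2-chloroethenyl]-2-methylcyclohexan-1-ol F1. Its chlorosulfite (SOCl2, CH2Cl2, 0 °C), collapsed with catalytic TiCl4, should deliver chloride from the front side with retention, which returns to the route at 15.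

Step 6. What may go wrong is hydrolysis of the hindered tetrasubstituted silyl enol ether in the aqueous medium before C–C bond formation, or insufficient catalyst control of the attacked face. The fallback sets out from silyl enol ether 10 and uses a fluoride-triggered, palladium-catalysed enantioselective allylic alkylation of Tsuji–Trost type (Pd2(dba)3, (R)-4-tert-butyl-2-[2-(diphenylphosphanyl)phenyl]-4,5-dihydrooxazole, diallyl carbonate, Bu4N[Ph3SiF2], THF, rt). This should give (2S,4R,5S)-4-(bromomethyl)-4,5-dichloro-2-methyl-2-(prop-2-en-1-yl)cyclohexan-1-one F2. Double-bond migration with RuHCl(CO)(PPh3)3 (toluene, 80 °C) should give (2R,4R,5S)-4-(bromomethyl)-4,5-dichloro-2-methyl-2-[(1E)-prop-1-en-1-yl]cyclohexan-1-one F3. Ozonolysis (O3, CH2Cl2, −78 °C; then Me2S) then gives keto aldehyde 12, where the route is rejoined.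

Step 9. What may go wrong is poor facial selectivity of hydride addition beside the quaternary carbon, or base-induced loss of HCl from the β-chloro ketone. The fallback sets out from hydroxy ketone 11. Evans–Saksena reduction with Me4NBH(OAc)3 (MeCN/AcOH, −20 °C) delivers hydride from boron held by the CH2OH group, that is to the carbonyl face syn to CH2OH, under acidic non-enolising conditions. It should give the trans diol (1S,2R,4R,5S)-4-(bromomethyl)-4,5-dichloro-2-(hydroxymethyl)-2-methylcyclohexan-1-ol F4. TEMPO (cat.) with PhI(OAc)2 (CH2Cl2, rt) should oxidise only the primary alcohol to (1S,2S,4S,5R)-5-(bromomethyl)-4,5-dichloro-2-hydroxy-1-methylcyclohexane-1-carbaldehyde F5. Chloro-olefination of F5 (CrCl2, CHCl3, THF, 65 °C) then gives alcohol 14, where the route is rejoined.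

Further compounds
F1 | step 10 | (1R,2R,4R,5S)-4-(bromomethyl)-4,5-dichloro-2-[(E)-2-chloroethenyl]-2-methylcyclohexan-1-ol | C[C@]1(/C=C/Cl)C[C@](Cl)(CBr)[C@@H](Cl)C[C@H]1O
F2 | step 6 | (2S,4R,5S)-4-(bromomethyl)-4,5-dichloro-2-methyl-2-(prop-2-en-1-yl)cyclohexan-1-one | C[C@]1(CC=C)C[C@](Cl)(CBr)[C@@H](Cl)CC1=O
F3 | step 6 | (2R,4R,5S)-4-(bromomethyl)-4,5-dichloro-2-methyl-2-[(1E)-prop-1-en-1-yl]cyclohexan-1-one | C[C@]1(/C=C/C)C[C@](Cl)(CBr)[C@@H](Cl)CC1=O
F4 | step 9 | (1S,2R,4R,5S)-4-(bromomethyl)-4,5-dichloro-2-(hydroxymethyl)-2-methylcyclohexan-1-ol | C[C@]1(CO)C[C@](Cl)(CBr)[C@@H](Cl)C[C@@H]1O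
F5 | step 9 | (1S,2S,4S,5R)-5-(bromomethyl)-4,5-dichloro-2-hydroxy-1-methylcyclohexane-1-carbaldehyde | C[C@]1(C=O)C[C@](Cl)(CBr)[C@@H](Cl)C[C@@H]1O
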